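## The problem

Kanzonol V (25) is a 2-arylbenzofuran without stereocentres, so every difficulty is one of position and of functional-group tolerance. Ring A, the benzo ring of the benzofuran, carries a 3-methylbut-2-enyl group at C5 beside a free hydroxyl at C6. Ring B (C1' to C6') is bonded to benzofuran C2 through C1', carries a 2,2-dimethyl-2H-pyran fused through its oxygen at C2' and its vinylic carbon at C3', and has a free hydroxyl at C4'. Ring B is therefore a resorcinol whose two oxygen atoms flank C3' and must be told apart: the pyran has to close on the C2' oxygen, whereas annulation of a 2,4-dihydroxyaryl carbonyl compound normally closes on the unhindered C4' oxygen. On ring A the prenyl group must go to C5 and not to C7, which electrophilic prenylation of a resorcinol does not ensure. A prenyl group next to a free phenol cyclises to a chroman under acid, and the chromene double bond does not survive acid, hydrogenation or strong oxidants, so the last steps must avoid all of these. The enabling feature is ring B read as a benzoate: carbon on C1', oxygen para to it on C4', hydrogen on C5' and C6', which is the pattern left when a 5-alkoxycarbonyl-2-pyranone takes up a ketene acetal and loses CO2 and an alcohol. The remaining C2'–O/C3'–C pair then corresponds to the C4 oxygen and C3 of a 4-hydroxy-2-pyranone, across which an enal fuses a 2H-pyran; such a pyranone has only one hydroxyl, so the C2'/C4' question is settled before the benzene ring exists.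

## Retrosynthesis

**Unmasking (25 from 24).** The last step cuts only two O–acyl bonds: the acetate on the C4' oxygen and the pivalate on the C6 oxygen of 24. Esters are preferred to acetal or silyl protection because methoxide removes them. Acid, which an acetal would need, threatens the C5 prenyl/C6 hydroxyl pair and the chromene. The esters must also survive acid chloride formation, phosphonium salt formation and ylide chemistry, which they should.

**Furan ring (24 from 15 and 21).** The O1–C2 and C2=C3 bonds are cut, which leads back to acid chloride 15 and the ortho-hydroxybenzyl phosphonium salt 21. The forward reaction is O-acylation followed by intramolecular Wittig olefination of the aryl ester. The neighbouring cut, heteroannulation of an ortho-halophenol with an arylalkyne, would require the ring B carboxyl to be reduced and homologated to an alkyne. The Wittig closure uses the carboxyl oxidation state as it stands, and both halves are complete before they meet. The forward step needs O-acylation to precede ylide formation, and the ylide must reach an ester carbonyl flanked by the pyran oxygen.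

**Ring A (21 from 20, 19, 17 and 16, with 18).** The C–P bond is cut back to benzyl alcohol 20 and this to aldehyde 19. The C5–prenyl bond of 19 is cut to aryl bromide 17 and prenylstannane 18. Bromide 17 is the 4-O-pivalate of the catalogue compound 16. The bromine of 16 marks C5 unambiguously, which direct prenylation of a resorcinol aldehyde would not do. The C2 hydroxyl of 16 is hydrogen-bonded to the aldehyde, so only the C4 hydroxyl is acylated and the C2 hydroxyl stays free to become O1.

**Ring B acid (15 from 14, 13 and 11).** Acid chloride 15 comes from acetoxy acid 14, this from hydroxy acid 13, and 13 from the methoxy ester 11 by cleavage of the O–CH3 and O–ethyl bonds. The demethylation is placed here because the methoxy group of 11 is para to the ester, which makes thiolate dealkylation easy, and because no prenyl group is present yet. On the finished, electron-rich skeleton the same operation would be far harder.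

**Benzene ring of the chromene (11 from 7 and 8).** The C3'–C4' and C5'–C6' bonds (chromene C4a–C5 and C6–C7) are cut, and a CO2 bridge and one methanol are restored. This gives the pyrano-fused 2-pyranone 7 and 1,1-dimethoxyethene 8. Against a resorcinol-based chromene synthesis, this cut needs no differentiation of two phenols. The precursor is an isolable bicyclic lactone, and the ester of 7 directs the regiochemistry. The forward reaction must take place at the pyranone diene and leave the 2H-pyran closed.

**Pyran ring (7 from 4 and 5).** The C4a–C4 bond and the O1–C2 bond of the 2H-pyran are cut, which gives hydroxypyranone 4 and 3-methylbut-2-enal 5. The forward reaction is the formal [3+3] annulation of a 4-hydroxy-2-pyranone with an enal. It is asked to condense at C3 of 4 and to close through the C4 oxygen.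

**Pyranone (4 from 1 and 2).** The ring C6 carbon and the ring oxygen bond are cut. Compound 4 is the known product of ethoxymethylenation of diethyl 3-oxopentanedioate 1 with triethyl orthoformate 2, followed by acid-mediated lactonisation by way of 3.

## Roads not taken

**Alternative 1:** The furan O1–C2 bond is cut and ring closure is run along a coumestan. In the forward direction the ortho hydroxyl of the aryl group of the 3-arylcoumarin A1 adds to coumarin C4, and dehydrogenation with Pd(OAc)2 and Cu(OAc)2 gives the coumestan A2. The lactone is then opened and its carbonyl carbon is removed as CO2, and the pyran is fused onto ring B afterwards.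

- Merits: the coumarin is available by a Perkin-type condensation from simple aromatic materials. The lactone oxygen is the C2' oxygen, so after excision the C2' hydroxyl is the only free one on ring B and the pyran regiochemistry is as secure as in the chosen plan.
- Weak points: a ring and a carbon are built only to be destroyed. Decarboxylation of a benzofuran-3-carboxylic acid normally needs copper at high temperature. Divalent palladium meets a prenyl group in the key step. The pyran still has to be added over two or three steps, and the acetal protecting groups must finally be removed with acid beside a prenylphenol and a chromene.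
- Comparison: Alternative 1 is better in resting on classical aromatic chemistry, with no cycloaddition on an untested pyranone. The chosen plan sets against it that no atom is excised, that no step needs forcing decarboxylation, and that the endgame is free of acid.

**Alternative 2:** Ring B is cut completely (C2'–C3', C4'–C5', C1'–C2') in a photochemical vinylketene benzannulation. Irradiation of diazoketone A3 gives a vinylketene by Wolff rearrangement. This adds siloxyalkyne A4 in a [2+2] sense; the cyclobutenone opens and recloses by 6π electrocyclisation to phenol A5. Oxidative closure of the C2' hydroxyl onto the C3' prenyl group and desilylation would finish the synthesis.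

- Merits: the connectivity of the annulation fixes every substituent of ring B in one step, and the C2' hydroxyl emerges free and unique. Only two steps follow the key step.
- Weak points: A3 needs diazo chemistry on a prenylated benzofuran enone, and A4 needs ynolate chemistry. The vinylketene carries a benzofuranyl group and can close onto benzofuran C3 on its own before it meets the alkyne. The later dehydrogenative pyran closure must act on one of two prenyl groups in an oxidisable molecule.
- Comparison: Alternative 2 is more convergent and has the shorter endgame. The chosen plan sets against it a catalogue dienophile, no diazo compound, no photochemical step and no oxidant in the presence of a prenyl group.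

**Alternative 3:** Ring A is cut at C4–C5 and C6–C7. The furo-fused 2-pyranone A6, a masked furan-2,3-quinodimethane, adds siloxyalkyne A4 across its C4 and C7 termini. Loss of CO2 gives the bis(triisopropylsilyl) ether A7, one desilylation away from the target.

- Merits: this is the most convergent of all the plans. The prenyl group arrives with the alkyne, so no aromatic prenylation is needed, and the endgame is a fluoride deprotection.
- Weak points: A6 has no acceptor group, so the orientation of A4 (prenyl at C5 or at C6) rests on weak polarisation only. The ortho-quinoid pyranone is likely to be labile. A6 must also already contain the complete chromene ring B, so the central regiochemical problem is moved into the synthesis of A6 and not solved.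
- Comparison: Alternative 3 is clearly better after the key step. The chosen plan sets against it a stable, ester-activated pyranone whose orientation is dictated, and it answers the ring B problem directly.

Key step: step 3

Assumption: compounds 8, 16 and 18 are taken as catalogue chemicals; 25 has no stereocentre, and alkene geometry matters only in the transient intermediate 6.

## Route

Step 1
Reactants: 1 diethyl 3-oxopentanedioate; 2 triethyl orthoformate
Product: 4 ethyl 4-hydroxy-2-oxo-2H-pyran-5-carboxylate, via ethoxymethylidene diester 3 (not isolated)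
Conditions: HC(OEt)3 (1.1 equiv), Ac2O, 130 °C; evaporate; 2 M aq HCl, rt
Reagents that add atoms: water, O
Why: Ethoxymethylenation of one active methylene of 1 (acetic anhydride takes up the ethanol) gives 3; aqueous acid hydrolyses the enol ether and the hydroxymethylene oxygen lactonises onto the distal ester, which is a known preparation of this 4-hydroxy-2-pyranone.

Step 2
Reactants: 4 ethyl 4-hydroxy-2-oxo-2H-pyran-5-carboxylate; 5 3-methylbut-2-enal
Product: 7 ethyl 2,2-dimethyl-5-oxo-2H,5H-pyrano[4,3-b]pyran-8-carboxylate, via Knoevenagel oxatriene 6 (not isolated)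
Conditions: piperidine (20 mol %), AcOH (20 mol %), Na2SO4, EtOAc, 80 °C
Reagents that add atoms: none
Why: Formal [3+3] annulation: Knoevenagel condensation of the iminium ion of 5 at C3 of 4 gives 1-oxatriene 6, which closes by oxa-6π electrocyclisation through the C4 oxygen to the fused 2-pyranone. A secondary amine salt is chosen because primary amines turn 4 into pyridones.

Step 3
Reactants: 7 ethyl 2,2-dimethyl-5-oxo-2H,5H-pyrano[4,3-b]pyran-8-carboxylate; 8 1,1-dimethoxyethene
Product: 11 ethyl 5-methoxy-2,2-dimethyl-2H-chromene-8-carboxylate, via bridged lactone adduct 9 (not isolated), via dihydrochromene ketal 10 (not isolated)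
Conditions: 8 (5 equiv), toluene, 110–120 °C, sealed tube (base-washed glass)
Reagents that add atoms: none
Why: The C8 ester and the lactone carbonyl make the 2-pyranone of 7 an electron-poor diene, and the electron-rich ketene acetal adds to it in an inverse-electron-demand Diels–Alder reaction, either concerted and asynchronous or stepwise through a zwitterion. The nucleophilic CH2 of 8 bonds to C7 of 7 (the CH next to the ring oxygen and beta to the ester, future C6') and the acetal carbon bonds to the ring-fusion carbon C4a (alpha to the lactone carbonyl, future C3'), giving bridged lactone 9. Retro-[4+2] loss of CO2 from 9 gives cyclohexadiene 10, and elimination of methanol aromatises it to 11. The closest known reaction type is the conversion of 5-alkoxycarbonyl-2-pyranones into 4-alkoxybenzoates with ketene acetals. The benzene ring is closed by the [4+2] cycloaddition, which makes both new bonds, followed by cycloreversion and elimination; no stereocentre remains, since the two bridgeheads of racemic 9 become aromatic carbons. Regioselectivity is required and is secured by the ester, which makes C7 the electrophilic terminus and so places the methoxy group para to the ester. Chemoselectivity is also required: the 2H-pyran alkene belongs to no electron-poor diene and should ignore an electron-rich alkene, and the lowest workable temperature keeps the pyran from reopening to oxatriene 6.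

Step 4
Reactants: 11 ethyl 5-methoxy-2,2-dimethyl-2H-chromene-8-carboxylate
Product: 13 5-hydroxy-2,2-dimethyl-2H-chromene-8-carboxylic acid, via phenol ester 12 (not isolated)
Conditions: NaSEt (3 equiv), DMF, 100 °C; then 2 M aq NaOH, 60 °C; 1 M HCl to pH 3, 0 °C
Reagents that add atoms: sodium hydroxide, [Na+].[OH-]
Why: SN2 demethylation of an aryl methyl ether by thiolate, fast here because the departing phenoxide is para to the ester; the chromene alkene is not a Michael acceptor, and hydroxide then saponifies the ester of 12 in the same flask.

Step 5
Reactants: 13 5-hydroxy-2,2-dimethyl-2H-chromene-8-carboxylic acid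
Product: 14 5-(acetyloxy)-2,2-dimethyl-2H-chromene-8-carboxylic acid
Conditions: Ac2O (1.3 equiv), 1 M aq NaOH (2.2 equiv), 0 °C; 1 M HCl to pH 3
Reagents that add atoms: acetic anhydride, CC(=O)OC(C)=O
Why: Chattaway acetylation: in cold aqueous alkali the phenoxide is acetylated while the carboxylate stays free, and any mixed anhydride is hydrolysed in the medium.

Step 6
Reactants: 14 5-(acetyloxy)-2,2-dimethyl-2H-chromene-8-carboxylic acid
Product: 15 5-(acetyloxy)-2,2-dimethyl-2H-chromene-8-carbonyl chloride
Conditions: (COCl)2 (1.2 equiv), DMF (cat.), CH2Cl2, 0 °C to rt; evaporate, use crude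
Reagents that add atoms: oxalyl chloride, ClC(=O)C(Cl)=O
Why: Vilsmeier-catalysed conversion of a benzoic acid into its chloride; the aryl acetate and the chromene alkene should tolerate the brief, cold exposure to HCl.

Step 7
Reactants: 16 5-bromo-2,4-dihydroxybenzaldehyde
Product: 17 2-bromo-4-formyl-5-hydroxyphenyl 2,2-dimethylpropanoate
Conditions: PivCl (1.05 equiv), Et3N, CH2Cl2, 0 °C
Reagents that add atoms: pivaloyl chloride, CC(C)(C)C(Cl)=O
Why: Selective O-acylation: the C2 hydroxyl is held in a hydrogen bond to the aldehyde, so the more acidic, free C4 hydroxyl takes the pivaloyl group.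

Step 8
Reactants: 17 2-bromo-4-formyl-5-hydroxyphenyl 2,2-dimethylpropanoate; 18 tributyl(3-methylbut-2-en-1-yl)stannane
Product: 19 4-formyl-5-hydroxy-2-(3-methylbut-2-en-1-yl)phenyl 2,2-dimethylpropanoate
Conditions: 18 (1.3 equiv), Pd(PPh3)4 (5 mol %), DMF, 95 °C
Reagents that add atoms: none
Why: Stille coupling of an aryl bromide with an allylic stannane: oxidative addition to zerovalent palladium, transmetallation and reductive elimination place the linear prenyl group on the carbon that held bromine, with aldehyde, phenol and pivalate as spectators.

Step 9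
Reactants: 19 4-formyl-5-hydroxy-2-(3-methylbut-2-en-1-yl)phenyl 2,2-dimethylpropanoate
Product: 20 5-hydroxy-4-(hydroxymethyl)-2-(3-methylbut-2-en-1-yl)phenyl 2,2-dimethylpropanoate
Conditions: NaBH4, THF/MeOH, 0 °C; aq NH4Cl
Reagents that add atoms: none
Why: Borohydride reduction of an aromatic aldehyde, fast at 0 °C; the hindered aryl pivalate should not be touched in the short reaction time.

Step 10
Reactants: 20 5-hydroxy-4-(hydroxymethyl)-2-(3-methylbut-2-en-1-yl)phenyl 2,2-dimethylpropanoate
Product: 21 {[4-(2,2-dimethylpropanoyloxy)-2-hydroxy-5-(3-methylbut-2-en-1-yl)phenyl]methyl}triphenylphosphonium bromide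
Conditions: PPh3·HBr (1.05 equiv), MeCN, 60 °C
Reagents that add atoms: triphenylphosphine hydrobromide, [PH+](c1ccccc1)(c1ccccc1)c1ccccc1.[Br-]
Why: The ortho-hydroxybenzyl alcohol ionises under the mild acid (benzyl cation or ortho-quinone methide) and is captured by triphenylphosphine; the phosphonium acid is too weak to protonate a trisubstituted alkene, as in the preparation of polyene Wittig salts from allylic alcohols.

Step 11
Reactants: 15 5-(acetyloxy)-2,2-dimethyl-2H-chromene-8-carbonyl chloride; 21 {[4-(2,2-dimethylpropanoyloxy)-2-hydroxy-5-(3-methylbut-2-en-1-yl)phenyl]methyl}triphenylphosphonium bromide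
Product: 24 2-[5-(acetyloxy)-2,2-dimethyl-2H-chromen-8-yl]-5-(3-methylbut-2-en-1-yl)-1-benzofuran-6-yl 2,2-dimethylpropanoate, via acyloxybenzyl phosphonium salt 22 (not isolated), via phosphorus ylide 23 (not isolated)
Conditions: 15 (1.0 equiv), Et3N (3.5 equiv), toluene, rt, then 110 °C
Reagents that add atoms: none
Why: Benzofuran synthesis by intramolecular Wittig reaction: the phenol of 21 is O-acylated to 22, triethylamine forms ylide 23, and the ylide attacks the neighbouring aryl ester carbonyl; loss of Ph3PO makes C2=C3 with the former acyl carbon as C2. One equivalent of 15 is used to limit C-acylation of the ylide.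

Step 12
Reactants: 24 2-[5-(acetyloxy)-2,2-dimethyl-2H-chromen-8-yl]-5-(3-methylbut-2-en-1-yl)-1-benzofuran-6-yl 2,2-dimethylpropanoate
Product: 25 Kanzonol V, 2,2-dimethyl-8-[6-hydroxy-5-(3-methylbut-2-en-1-yl)-1-benzofuran-2-yl]-2H-chromen-5-ol
Conditions: NaOMe (3 equiv), MeOH/THF, 0 °C to rt, argon; aq NH4Cl
Reagents that add atoms: none
Why: Methoxide transesterification should cleave both aryl esters at room temperature; no acid is involved, so neither the prenyl/phenol pair nor the chromene is put at risk.

## Compound list

1 | diethyl 3-oxopentanedioate (diethyl 3-oxoglutarate) | CCOC(=O)CC(=O)CC(=O)OCC | starting material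
2 | triethyl orthoformate | CCOC(OCC)OCC | starting material
3 | diethyl 2-(ethoxymethylidene)-3-oxopentanedioate (E/Z mixture) | CCOC=C(C(=O)OCC)C(=O)CC(=O)OCC | intermediate (not isolated)
4 | ethyl 4-hydroxy-2-oxo-2H-pyran-5-carboxylate | CCOC(=O)C1=COC(=O)C=C1O | intermediate
5 | 3-methylbut-2-enal | CC(C)=CC=O | starting material
6 | ethyl (3E)-3-(3-methylbut-2-en-1-ylidene)-2,4-dioxo-3,4-dihydro-2H-pyran-5-carboxylate (the isomer able to close) | CCOC(=O)C1=COC(=O)/C(=C/C=C(C)C)C1=O | intermediate (not isolated)
7 | ethyl 2,2-dimethyl-5-oxo-2H,5H-pyrano[4,3-b]pyran-8-carboxylate | CCOC(=O)C1=COC(=O)C2=C1OC(C)(C)C=C2 | intermediate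
8 | 1,1-dimethoxyethene | C=C(OC)OC | starting material
9 | racemic bridged lactone from addition of 8 across C7 and C4a of 7 (2-oxabicyclo[2.2.2]oct-5-en-3-one core; new bonds C7–CH2 and C4a–C(OMe)2; the bridge fixes the relative configuration of the two bridgeheads) | CCOC(=O)C1=C2OC(C)(C)C=CC23C(=O)OC1CC3(OC)OC | intermediate (not isolated)
10 | ethyl 5,5-dimethoxy-2,2-dimethyl-5,6-dihydro-2H-chromene-8-carboxylate | CCOC(=O)C1=CCC(OC)(OC)C2=C1OC(C)(C)C=C2 | intermediate (not isolated)
11 | ethyl 5-methoxy-2,2-dimethyl-2H-chromene-8-carboxylate | CCOC(=O)c1ccc(OC)c2c1OC(C)(C)C=C2 | intermediate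
12 | ethyl 5-hydroxy-2,2-dimethyl-2H-chromene-8-carboxylate (present as its sodium phenoxide) | CCOC(=O)c1ccc(O)c2c1OC(C)(C)C=C2 | intermediate (not isolated)
13 | 5-hydroxy-2,2-dimethyl-2H-chromene-8-carboxylic acid | OC(=O)c1ccc(O)c2c1OC(C)(C)C=C2 | intermediate
14 | 5-(acetyloxy)-2,2-dimethyl-2H-chromene-8-carboxylic acid | CC(=O)Oc1ccc(C(=O)O)c2c1C=CC(C)(C)O2 | intermediate
15 | 5-(acetyloxy)-2,2-dimethyl-2H-chromene-8-carbonyl chloride | CC(=O)Oc1ccc(C(Cl)=O)c2c1C=CC(C)(C)O2 | intermediate
16 | 5-bromo-2,4-dihydroxybenzaldehyde | O=Cc1cc(Br)c(O)cc1O | starting material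
17 | 2-bromo-4-formyl-5-hydroxyphenyl 2,2-dimethylpropanoate | CC(C)(C)C(=O)Oc1cc(O)c(C=O)cc1Br | intermediate
18 | tributyl(3-methylbut-2-en-1-yl)stannane | CCCC[Sn](CCCC)(CCCC)CC=C(C)C | starting material
19 | 4-formyl-5-hydroxy-2-(3-methylbut-2-en-1-yl)phenyl 2,2-dimethylpropanoate | CC(C)=CCc1cc(C=O)c(O)cc1OC(=O)C(C)(C)C | intermediate
20 | 5-hydroxy-4-(hydroxymethyl)-2-(3-methylbut-2-en-1-yl)phenyl 2,2-dimethylpropanoate | CC(C)=CCc1cc(CO)c(O)cc1OC(=O)C(C)(C)C | intermediate
21 | {[4-(2,2-dimethylpropanoyloxy)-2-hydroxy-5-(3-methylbut-2-en-1-yl)phenyl]methyl}triphenylphosphonium bromide | CC(C)=CCc1cc(C[P+](c2ccccc2)(c2ccccc2)c2ccccc2)c(O)cc1OC(=O)C(C)(C)C.[Br-] | intermediate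
22 | (2-{[5-(acetyloxy)-2,2-dimethyl-2H-chromene-8-carbonyl]oxy}-4-(2,2-dimethylpropanoyloxy)-5-(3-methylbut-2-en-1-yl)benzyl)triphenylphosphonium bromide | CC(C)=CCc1cc(C[P+](c2ccccc2)(c2ccccc2)c2ccccc2)c(OC(=O)c2ccc(OC(C)=O)c3c2OC(C)(C)C=C3)cc1OC(=O)C(C)(C)C.[Br-] | intermediate (not isolated)
23 | ylide of 22: 2-[(triphenyl-λ5-phosphanylidene)methyl]-5-(2,2-dimethylpropanoyloxy)-4-(3-methylbut-2-en-1-yl)phenyl 5-(acetyloxy)-2,2-dimethyl-2H-chromene-8-carboxylate | CC(C)=CCc1cc(C=P(c2ccccc2)(c2ccccc2)c2ccccc2)c(OC(=O)c2ccc(OC(C)=O)c3c2OC(C)(C)C=C3)cc1OC(=O)C(C)(C)C | intermediate (not isolated)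
24 | 2-[5-(acetyloxy)-2,2-dimethyl-2H-chromen-8-yl]-5-(3-methylbut-2-en-1-yl)-1-benzofuran-6-yl 2,2-dimethylpropanoate | CC(C)=CCc1cc2cc(-c3ccc(OC(C)=O)c4c3OC(C)(C)C=C4)oc2cc1OC(=O)C(C)(C)C | intermediate
25 | Kanzonol V | CC(C)=CCc1cc2cc(-c3ccc(O)c4c3OC(C)(C)C=C4)oc2cc1O | target

## Step count and least certain steps

Total: 12 steps. Longest linear sequence: 8 steps (steps 1 to 6, 11 and 12). The ring A branch (steps 7 to 10) joins at step 11.

**Step 3 (key step).** The cycloaddition may be slow, because the ring-fusion terminus C4a is fully substituted and the C4 oxygen donates into the diene. At the temperature then needed the ketene acetal may oligomerise. The 2H-pyran may also reopen reversibly to oxatriene 6, which is itself a heterodiene for ketene acetals, so that material is drained into a hetero-Diels–Alder pathway. The fallback gives up the cycloaddition and closes the pyran on a preformed benzoate. It does not set out from a compound of the route but replaces compounds 1 to 11, starting from commercial methyl 2-hydroxy-4-methoxybenzoate F1. O-Alkylation of F1 with 3-chloro-3-methylbut-1-yne (K2CO3, KI, CuI, acetone) would give methyl 4-methoxy-2-[(2-methylbut-3-yn-2-yl)oxy]benzoate F2. Heating in N,N-diethylaniline at about 190 °C (propargyl Claisen rearrangement, hydrogen shift, oxa-6π closure at the only free ortho position) would give methyl 5-methoxy-2,2-dimethyl-2H-chromene-8-carboxylate F3. F3 under the conditions of step 4 returns to the route at 13.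

**Step 8.** Transmetallation of the allylic stannane may leak through the allyl-transposed pathway and deliver some 1,1-dimethylallyl isomer. The free phenol may also protonate the stannane. The fallback sets out from 17 and installs the chain in two stages without regiochemical ambiguity. Stille coupling with allyltributylstannane gives 4-formyl-5-hydroxy-2-(prop-2-en-1-yl)phenyl 2,2-dimethylpropanoate F4. Cross-metathesis of F4 with 2-methylbut-2-ene (second-generation Grubbs catalyst, CH2Cl2, 40 °C) returns to the route at 19.

**Step 10.** Addition of HBr across the prenyl double bond, or acid-induced degradation of the prenyl group during the heated salt formation, would erode the product. The fallback sets out from 17 and postpones the prenylation until after the furan is closed.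
- Reduction of 17 with NaBH4 gives 2-bromo-5-hydroxy-4-(hydroxymethyl)phenyl 2,2-dimethylpropanoate F5.
- PPh3·HBr gives {[5-bromo-4-(2,2-dimethylpropanoyloxy)-2-hydroxyphenyl]methyl}triphenylphosphonium bromide F6.
- Treatment with 15 and Et3N as in step 11 passes through the O-aroyl phosphonium salt F7 and its ylide F8 (neither isolated) to 2-[5-(acetyloxy)-2,2-dimethyl-2H-chromen-8-yl]-5-bromo-1-benzofuran-6-yl 2,2-dimethylpropanoate F9.
- Stille coupling of F9 with 18 returns to the route at 24.

**Step 11.** Three things may go wrong: C-acylation of the ylide by acid chloride still present (leading to a 3-aroylbenzofuran), acetyl transfer from the aryl acetate to a phenoxide, and slow olefination of an ester carbonyl flanked by the pyran oxygen. The fallback replaces the Wittig closure by a reductive carbonyl–ester coupling and sets out from 19 and 15, so it also bypasses steps 9 and 10. Acylation of 19 with 15 (Et3N, DMAP, CH2Cl2) gives 2-formyl-5-(2,2-dimethylpropanoyloxy)-4-(3-methylbut-2-en-1-yl)phenyl 5-(acetyloxy)-2,2-dimethyl-2H-chromene-8-carboxylate F10. McMurry-type cyclisation of F10 with low-valent titanium (TiCl3, Zn, DME, reflux, slow addition) returns to the route at 24.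

## Further compounds

F1 | step 3 | methyl 2-hydroxy-4-methoxybenzoate | COC(=O)c1ccc(OC)cc1O
F2 | step 3 | methyl 4-methoxy-2-[(2-methylbut-3-yn-2-yl)oxy]benzoate | COC(=O)c1ccc(OC)cc1OC(C)(C)C#C
F3 | step 3 | methyl 5-methoxy-2,2-dimethyl-2H-chromene-8-carboxylate | COC(=O)c1ccc(OC)c2c1OC(C)(C)C=C2
F4 | step 8 | 4-formyl-5-hydroxy-2-(prop-2-en-1-yl)phenyl 2,2-dimethylpropanoate | C=CCc1cc(C=O)c(O)cc1OC(=O)C(C)(C)C
F5 | step 10 | 2-bromo-5-hydroxy-4-(hydroxymethyl)phenyl 2,2-dimethylpropanoate | CC(C)(C)C(=O)Oc1cc(O)c(CO)cc1Br
F6 | step 10 | {[5-bromo-4-(2,2-dimethylpropanoyloxy)-2-hydroxyphenyl]methyl}triphenylphosphonium bromide | CC(C)(C)C(=O)Oc1cc(O)c(C[P+](c2ccccc2)(c2ccccc2)c2ccccc2)cc1Br.[Br-]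
F7 | step 10 | (2-{[5-(acetyloxy)-2,2-dimethyl-2H-chromene-8-carbonyl]oxy}-5-bromo-4-(2,2-dimethylpropanoyloxy)benzyl)triphenylphosphonium bromide | CC(C)(C)C(=O)Oc1cc(OC(=O)c2ccc(OC(C)=O)c3c2OC(C)(C)C=C3)c(C[P+](c2ccccc2)(c2ccccc2)c2ccccc2)cc1Br.[Br-]
F8 | step 10 | ylide of F7: 4-bromo-5-(2,2-dimethylpropanoyloxy)-2-[(triphenyl-λ5-phosphanylidene)methyl]phenyl 5-(acetyloxy)-2,2-dimethyl-2H-chromene-8-carboxylate | CC(C)(C)C(=O)Oc1cc(OC(=O)c2ccc(OC(C)=O)c3c2OC(C)(C)C=C3)c(C=P(c2ccccc2)(c2ccccc2)c2ccccc2)cc1Br
F9 | step 10 | 2-[5-(acetyloxy)-2,2-dimethyl-2H-chromen-8-yl]-5-bromo-1-benzofuran-6-yl 2,2-dimethylpropanoate | CC(=O)Oc1ccc(-c2cc3cc(Br)c(OC(=O)C(C)(C)C)cc3o2)c2c1C=CC(C)(C)O2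
F10 | step 11 | 2-formyl-5-(2,2-dimethylpropanoyloxy)-4-(3-methylbut-2-en-1-yl)phenyl 5-(acetyloxy)-2,2-dimethyl-2H-chromene-8-carboxylate | CC(C)=CCc1cc(C=O)c(OC(=O)c2ccc(OC(C)=O)c3c2OC(C)(C)C=C3)cc1OC(=O)C(C)(C)C
A1 | alternative 1 | 3-[2-hydroxy-4-(methoxymethoxy)-5-(3-methylbut-2-en-1-yl)phenyl]-7-(methoxymethoxy)-2H-chromen-2-one | O=c1oc2cc(OCOC)ccc2cc1-c1cc(CC=C(C)C)c(OCOC)cc1O
A2 | alternative 1 | 3,9-bis(methoxymethoxy)-8-(3-methylbut-2-enyl)-6H-benzofuro[3,2-c]chromen-6-one | O=c1oc2cc(OCOC)ccc2c2oc3cc(OCOC)c(CC=C(C)C)cc3c12
A3 | alternative 2 | (3E)-1-diazo-4-[5-(3-methylbut-2-en-1-yl)-6-(triisopropylsilyloxy)-1-benzofuran-2-yl]but-3-en-2-one | [N-]=[N+]=CC(=O)/C=C/c1cc2cc(CC=C(C)C)c(O[Si](C(C)C)(C(C)C)C(C)C)cc2o1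
A4 | alternative 2 | triisopropyl[(5-methylhex-4-en-1-yn-1-yl)oxy]silane | CC(C)=CCC#CO[Si](C(C)C)(C(C)C)C(C)C
A5 | alternative 2 | 2-[2-hydroxy-3-(3-methylbut-2-enyl)-4-(triisopropylsilyloxy)phenyl]-5-(3-methylbut-2-enyl)-6-(triisopropylsilyloxy)benzofuran | CC(C)=CCc1cc2cc(-c3ccc(O[Si](C(C)C)(C(C)C)C(C)C)c(CC=C(C)C)c3O)oc2cc1O[Si](C(C)C)(C(C)C)C(C)C
A6 | alternative 3 | 2-[2,2-dimethyl-5-(triisopropylsilyloxy)-2H-chromen-8-yl]-6H-furo[3,2-c]pyran-6-one | O=C1OC=C2C=C(c3ccc(O[Si](C(C)C)(C(C)C)C(C)C)c4c3OC(C)(C)C=C4)OC2=C1
A7 | alternative 3 | bis(triisopropylsilyl) ether of Kanzonol V | CC(C)=CCc1cc2cc(-c3ccc(O[Si](C(C)C)(C(C)C)C(C)C)c4c3OC(C)(C)C=C4)oc2cc1O[Si](C(C)C)(C(C)C)C(C)C
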